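The pitfall in a flask that starts with undissolved solid is to treat the target as a straight line from the origin, and so to scale a yield as if it began at once.

| flask | solid substrate | temperature | remark | time |
|---|---|---|---|---|
| epsilon | 0.0013 M | 38 °C | run made earlier |  |
| delta | 0.0030 M | 65 °C | run made earlier |  |
| autumn | 0.0020 M | 50 °C |  | 2.0 min |
| spring | 0.0020 M | 75 °C |  | 2.0 min |
| noon | 0.0020 M |  | at 25 °C until 1.0 min, from then on at 75 °C | 2.0 min |
| winter | 0.0020 M | 25 °C |  | 2.0 min |

epsilon run (percent of the solid substrate charged)

| time / min | target / % |
|---|---|
| 0.333 | 0.3 |
| 0.667 | 1.4 |
| 0.833 | 1.2 |
| 2.00 | 5.9 |
| 4.00 | 8.0 |

delta run (percent of the solid substrate charged)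

| time / s | target / % |
|---|---|
| 12.0 | 0.9 |
| 25.0 | 2.9 |
| 40.0 | 6.4 |
| 60.0 | 10.0 |

(each reading ± 0.5 percentage points)

- a species is counted by the solid substrate in it: one self-condensation product counts as two
- given per volume of solution although it is solid: solid substrate
- the numbers in the tables scatter with a standard deviation of 0.5 percentage points
- steps that have been proposed: solid substrate <-> starting material; starting material + 2 target -> 3 target; 2 starting material -> self-condensation product; starting material -> target
- at the start none of the solid substrate is in solution
- what has only dissolved of solid substrate counts as not reacted

1. the best flask by amount of target, in percent of the solid substrate charged; "all alike" if 1.5 percentage points covers them all (autumn / spring / noon / winter / all alike)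
2. amount of target at the end, in percent of the solid substrate charged, autumn
3. amount of target at the end, in percent of the solid substrate charged, spring
4. amount of target at the end, in percent of the solid substrate charged, noon
5. amount of target at the end, in percent of the solid substrate charged, winter

In the first instants nothing is in solution, so the proposed steps have nothing to act on until the solid substrate dissolves. If [starting material] then rises in step with time, the target, fed from it, rises with the square of time. A run on that square can therefore be described by its square-law time: the reading time divided by the square root of the target, taken as a fraction of the charge. The reading of the epsilon run at 2.00 min gives 8.23 min, and the reading of the delta run at 60.0 s gives 3.16 min. Between the two temperatures this gives 19.6 K as the doubling interval, the temperature rise that divides the square-law time by 2. The two runs also differ in charge, and this reckoning sets that aside.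

In the middle of a run, a dissolved molecule meets a fork. It can become target, directly or with the help of two target, or it can pair with another starting material into self-condensation product. The balance of these exits is the selectivity, and the readings do not show it directly.

Towards the end the square fails. The epsilon run reads 8.0% at 4.00 min, less than the 23.6% the square asks for. The square-law time of the delta run also lengthens along that run, from 2.45 min at 25.0 s to 3.16 min at 60.0 s, so carrying it out to 2.0 min leans high.

With these numbers, the reckoning here gives 2.35% for winter and 13.8% for autumn. At 75 °C the square-law time is 2.22 min, which gives 81.3% for spring. Noon is bracketed by a fresh hot minute, 20.3%, and by the second minute of spring, 61.0%. Spring stands highest in this reckoning.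

The forecast, which differs from this reckoning on spring, named spring as best, with 11% for autumn, 24% for spring, 16% for noon and 3% for winter, and called these “rough extrapolations”. The flasks give 11.5% for autumn, 63.7% for spring, 35.4% for noon and 0.918% for winter, with spring best.

    solid substrate ⇌ starting material, rate k1*(cs1 - [starting material]) while solid is left; crystals form when [starting material] > cs1 (solubility = 1.20 mM, k = 0.0120 /s)
    starting material + 2 target → 3 target (k = 38000 /M²/s, Ea = 27.0 kJ/mol)
    2 starting material → self-condensation product (k = 38.0 /M/s, Ea = 42.0 kJ/mol)
    starting material → target (k = 5.00 × 10⁻⁴ /s, Ea = 95.0 kJ/mol)
    (constants at 25 °C)

Spring ends 18 percentage points below the reckoning, on the side the lengthening square-law time announced, and noon lies inside its bracket. The neighbouring flask is spring kept at 60 °C, with the same charge and time. That temperature lies 0.765 doubling intervals below spring, so the square-law time is 3.78 min and the reckoning gives 28.0%. That flask ends with 28.4% of target and 28% of the solid substrate still there, solid or dissolved.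

The data were generated by integration with constants of no real substance.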